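The runs were generated by integration with constants of no real substance, noise included.

4 questions came with your hunch, and we build our answer on one quantity.

in all of them: substrate 17 mM; gas phase 0.99 mM (held)
- south-west: catalyst 2.9 mM; run made earlier
- north-west: catalyst 2.7 mM; run made earlier
- elm: catalyst 2.0 mM; time 5.0 h
- birch: catalyst 2.4 mM; time 5.0 h

| run | time / h | uncatalysed product / % | over-reaction product / % | substrate / % | target / % |
|---|---|---|---|---|---|
| south-west | 0.250 | 8.6 | 1.4 | 68.0 | 22.3 |
| south-west | 0.667 | 18.0 | 5.5 | 33.8 | 42.1 |
| south-west | 1.33 | 24.3 | 18.6 | 10.3 | 47.2 |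
| south-west | 2.00 | 26.6 | 30.4 | 3.4 | 40.7 |
| south-west | 2.50 | 26.9 | 37.9 | 0.8 | 34.4 |
| south-west | 4.00 | 26.9 | 54.4 | 0.3 | 18.7 |
| north-west | 0.667 | 18.1 | 5.9 | 36.3 | 40.2 |
| north-west | 1.33 | 25.7 | 17.6 | 11.7 | 46.2 |
| north-west | 2.00 | 27.5 | 29.6 | 3.4 | 39.9 |
| north-west | 2.50 | 28.3 | 36.6 | 1.7 | 33.4 |
| north-west | 3.00 | 28.8 | 43.2 | 0.1 | 28.3 |
| north-west | 4.00 | 28.7 | 52.5 | 0 | 18.5 |

(readings scatter by 0.3 percentage points)

- which of these there is most of at the end, counted by the substrate in it, elm (substrate / uncatalysed product / target / over-reaction product)
- which of these there is most of at the end, counted by the substrate in it, birch (substrate / uncatalysed product / target / over-reaction product)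
- final amount of the leader among these, as a percentage of the substrate charged, in elm
- final amount of the leader among these, as a percentage of the substrate charged, in birch

- at the start none of the gas phase is in solution

In the south-west run the uncatalysed product reads 26.9 % at 2.50 h and 26.9 % at 4.00 h, so its last reading gives the final split. We assume the catalysed path grows with c(catalyst) and the uncatalysed path does not.

Then we can define the break-even catalyst c*, the c(catalyst) at which the two paths take equal shares of the substrate. It is a selectivity factor in concentration units: c(catalyst) times the uncatalysed product, divided by the rest. South-west gives 1.07 mM and north-west 1.09 mM. These agree, so we carry 1.08 mM.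

On that assumption the final uncatalysed share is c*/(c* + c(catalyst)). That is 35.0 % in elm and 31.0 % in birch.

We take the rest to pass through target. South-west's substrate decay reads 1.72 h⁻¹. Scaled by c* + c(catalyst), that becomes 1.33 h⁻¹ in elm and 1.51 h⁻¹ in birch. South-west's target tail reads 0.406 h⁻¹. Two first-order steps in series then leave 12.1 % target in elm and 12.3 % in birch at 5.0 h. So we reckon over-reaction product leads, with 52.9 % in elm and 56.7 % in birch.

The forecast names over-reaction product for elm and over-reaction product for birch, at 49 % and 54 %. Both figures are lower than ours. It takes the target tail as one that “barely depends on catalyst”.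

The flasks give over-reaction product at 53.3 % in elm and over-reaction product at 57.1 % in birch, so the forecast stands within its margins. Uncatalysed product reaches 34.9 % in elm and 30.9 % in birch.

    gas phase ⇌ dissolved gas, rate k1*(csat - [dissolved gas]) (kL = 0.0310 s⁻¹)
    dissolved gas + target → over-reaction product (k = 0.120 L mol⁻¹ s⁻¹)
    substrate + dissolved gas → uncatalysed product (k = 0.150 L mol⁻¹ s⁻¹)
    substrate + dissolved gas + catalyst → catalyst + target (k = 140 L² mol⁻² s⁻¹)

Both substrate steps hold dissolved gas once. Birch read at 2.0 h still has 4.41 % substrate, so our share gives 29.6 % uncatalysed product, and that flask holds 29.5 %. There target leads with 38.4 %.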